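**Plan**

- Retrosynthesis: the depside ester bond between O4 of ring A (the salicylic acid ring) and the carbonyl of ring B (the 2,4-dimethoxy-6-propylbenzoyl unit) is cut first; ring B then gives up its carboxyl carbon and goes back to 1,3-dimethoxy-5-propylbenzene.
- Ring A is taken down to the cyclohexane-1,3-dione oxidation level and cut at C1–C6 and C2–C3.
- Enabling feature: ring A carries its carboxyl on C1, oxygen on C2 and C4 and the propyl chain on C6, so C1, C2 and the carboxyl are a malonate, and C3–C6 with the propyl chain are (E)-hept-3-en-2-one.
- Forward: the ring B acid is made by formylation and oxidation; ring A (the only ring formed) arises by Michael–Claisen annulation and is dehydrogenated to the benzyl resorcylate; the halves are joined by esterification at the 4-OH and the benzyl ester is removed last.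
- Stereochemistry: the target has no stereocenter; the two sp3 centers of the annulation product (racemic, trans by equilibration) vanish on aromatization. O4 is distinguished from O2 by the hydrogen bond that ties the 2-OH to the ester.

Key step: step 3

Assumption: the Michael adduct and the cyclohexenone intermediates of steps 3 and 4 are racemic, and their SMILES show one enantiomer of the stated relative configuration; a 1 M solution of NaOCH2Ph in benzyl alcohol is taken as a commercial reagent.

**Route**

Step 1
Reactants: 1 1,3-dimethoxy-5-propylbenzene
Product: 3 2,4-dimethoxy-6-propylbenzaldehyde, via iminium chloride 2 (not isolated)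
Conditions: POCl3, DMF, 0 °C → 70 °C; then ice/H2O
Reagents that add atoms: N,N-dimethylformamide, CN(C)C=O; water, O
Why: Vilsmeier–Haack formylation, in which the chloroiminium ion from DMF and POCl3 attacks the ring carbon para to one methoxy group, ortho to the other and next to the propyl chain rather than the more crowded carbon between the two methoxy groups, and water then hydrolyzes the iminium salt to the aldehyde.

Step 2
Reactants: 3 2,4-dimethoxy-6-propylbenzaldehyde
Product: 4 2,4-dimethoxy-6-propylbenzoic acid
Conditions: NaClO2, NaH2PO4, 2-methylbut-2-ene, t-BuOH/H2O, rt
Reagents that add atoms: sodium chlorite, [Na+].[O-]Cl=O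
Why: Pinnick oxidation, in which chlorous acid adds to the aldehyde and fragments to the acid and HOCl, which the alkene traps before it can chlorinate the electron-rich ring.

Step 3
Reactants: 5 dibenzyl malonate; 6 (E)-hept-3-en-2-one
Product: 9 benzyl (1S*,6R*)-2-hydroxy-4-oxo-6-propylcyclohex-2-ene-1-carboxylate, via Michael adduct 7 (not isolated), via sodium enolate 8 (not isolated)
Conditions: NaOCH2Ph (1.1 equiv, 1 M in PhCH2OH), THF, 0 °C → 65 °C; then 1 M HCl, 0 °C
Reagents that add atoms: none
Why: Benzyloxide deprotonates the malonate, whose stabilized anion adds in a Michael reaction to the β-carbon (C4) of the enone and so forms the C1–C6 bond of ring A, and after proton transfer the methyl-side ketone enolate attacks one benzyl ester in a Claisen condensation that forms C2–C3 and expels benzyloxide. The closest known reaction type is the Michael–Claisen annulation of dialkyl malonates onto alkenyl methyl ketones that gives 6-alkyl-dihydroresorcylates. The ring closes in the 6-(enolendo)-exo-trig mode, the only feasible one because the enolate on the internal methylene could reach an ester only through a four-membered ring. C6 arises without control as a racemate, and C1, which stays acidic between the ester and the enolized dione, settles under equilibration with ester and propyl trans and pseudo-equatorial; both centers disappear in step 4. The step needs 1,4- over 1,2-addition, which the soft malonate anion and the reversibility of carbonyl addition provide, and it needs ring closure to win over retro-Michael cleavage, which the irreversible deprotonation of the acidic dione to enolate 8 secures. Using benzyloxide with benzyl esters makes any alkoxide exchange degenerate, so the ester needed for the final hydrogenolysis is kept.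

Step 4
Reactants: 9 benzyl (1S*,6R*)-2-hydroxy-4-oxo-6-propylcyclohex-2-ene-1-carboxylate
Product: 11 benzyl 2,4-dihydroxy-6-propylbenzoate, via iodo dione 10 (not isolated)
Conditions: I2 (0.2 equiv), DMSO, 80 °C
Reagents that add atoms: none
Why: Iodine-catalyzed oxidative aromatization of a cyclohexane-1,3-dione, in which iodination at the enolic C3 is followed by loss of HI through the dienol and tautomerization to the resorcinol, DMSO reoxidizes HI to I2, and the gain of aromaticity drives the reaction while the benzyl ester is left alone.

Step 5
Reactants: 4 2,4-dimethoxy-6-propylbenzoic acid; 11 benzyl 2,4-dihydroxy-6-propylbenzoate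
Product: 13 benzyl 4-[(2,4-dimethoxy-6-propylbenzoyl)oxy]-2-hydroxy-6-propylbenzoate, via mixed anhydride 12 (not isolated)
Conditions: (CF3CO)2O, toluene, 0 °C → rt
Reagents that add atoms: none
Why: Trifluoroacetic anhydride-mediated esterification (mixed anhydride method), in which the mixed anhydride of the hindered, electron-rich acid acts as an acylium donor toward the free 4-OH, while the 2-OH is held in a hydrogen bond to the neighboring ester carbonyl and shielded by it, the usual site selectivity of 2,4-dihydroxybenzoates.

Step 6
Reactants: 13 benzyl 4-[(2,4-dimethoxy-6-propylbenzoyl)oxy]-2-hydroxy-6-propylbenzoate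
Product: 14 4-[(2,4-dimethoxy-6-propylbenzoyl)oxy]-2-hydroxy-6-propylbenzoic acid
Conditions: H2 (1 atm), 10% Pd/C, EtOAc, rt
Reagents that add atoms: none
Why: Catalytic hydrogenolysis of a benzyl ester under neutral conditions at room temperature, which leaves the aryl ester and the methyl ethers intact and avoids decarboxylation of the salicylic acid.

**Compound list**

1 | 1,3-dimethoxy-5-propylbenzene | CCCc1cc(OC)cc(OC)c1 | starting material
2 | N-[(2,4-dimethoxy-6-propylphenyl)methylidene]-N-methylmethanaminium chloride | CCCc1cc(OC)cc(OC)c1C=[N+](C)C.[Cl-] | intermediate
3 | 2,4-dimethoxy-6-propylbenzaldehyde | CCCc1cc(OC)cc(OC)c1C=O | intermediate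
4 | 2,4-dimethoxy-6-propylbenzoic acid | CCCc1cc(OC)cc(OC)c1C(=O)O | intermediate
5 | dibenzyl malonate | O=C(CC(=O)OCc1ccccc1)OCc1ccccc1 | starting material
6 | (E)-hept-3-en-2-one | CCC/C=C/C(C)=O | starting material
7 | dibenzyl 2-(2-oxoheptan-4-yl)propanedioate (racemic Michael adduct) | CCC[C@@H](C(C(=O)OCc1ccccc1)C(=O)OCc1ccccc1)CC(C)=O | intermediate
8 | sodium trans-6-(benzyloxycarbonyl)-3-oxo-5-propylcyclohex-1-en-1-olate (racemic; sodium enolate of 9) | CCC[C@@H]1CC(=O)C=C([O-])[C@H]1C(=O)OCc1ccccc1.[Na+] | intermediate
9 | benzyl (1S*,6R*)-2-hydroxy-4-oxo-6-propylcyclohex-2-ene-1-carboxylate (racemic; ester and propyl trans) | CCC[C@@H]1CC(=O)C=C(O)[C@H]1C(=O)OCc1ccccc1 | intermediate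
10 | benzyl (1S*,6R*)-2-hydroxy-3-iodo-4-oxo-6-propylcyclohex-2-ene-1-carboxylate (racemic) | CCC[C@@H]1CC(=O)C(I)=C(O)[C@H]1C(=O)OCc1ccccc1 | intermediate
11 | benzyl 2,4-dihydroxy-6-propylbenzoate | CCCc1cc(O)cc(O)c1C(=O)OCc1ccccc1 | intermediate
12 | 2,4-dimethoxy-6-propylbenzoic trifluoroacetic anhydride | CCCc1cc(OC)cc(OC)c1C(=O)OC(=O)C(F)(F)F | intermediate
13 | benzyl 4-[(2,4-dimethoxy-6-propylbenzoyl)oxy]-2-hydroxy-6-propylbenzoate | CCCc1cc(OC(=O)c2c(CCC)cc(OC)cc2OC)cc(O)c1C(=O)OCc1ccccc1 | intermediate
14 | 4-[(2,4-dimethoxy-6-propylbenzoyl)oxy]-2-hydroxy-6-propylbenzoic acid | CCCc1cc(OC(=O)c2c(CCC)cc(OC)cc2OC)cc(O)c1C(=O)O | target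

**Count and risks**

Total step count: 6. Longest linear sequence: 4 steps (5 and 6 → 9 → 11 → 13 → 14; the branch 1 → 3 → 4 → 13 → 14 is equally long).

Steps most likely to fail:

Step 4 (aromatization). Iodination of the electron-rich resorcinol ring as it forms may withdraw iodine from the catalytic cycle, or HI may build up and cleave the benzyl ester, so that conversion stalls. The fallback sets out from 9 and separates halogenation from elimination. One equivalent of N-bromosuccinimide in CH2Cl2 at 0 °C should brominate the enolic C3 and give benzyl (1S*,6R*)-3-bromo-2-hydroxy-4-oxo-6-propylcyclohex-2-ene-1-carboxylate F1. Warming this bromo dione with Li2CO3 in DMF at 100 °C should remove HBr through the dienol and come back to the route at 11, with no free halogen present when the resorcinol appears.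

Step 5 (depside ester). The acylium-type donor may attack a ring carbon of the resorcinol instead of oxygen, or the mixed anhydride may transfer its trifluoroacetyl group so that the hindered aroyl group is not delivered. The fallback sets out from 4, which oxalyl chloride and catalytic DMF in CH2Cl2 should convert into 2,4-dimethoxy-6-propylbenzoyl chloride F2. Adding this acid chloride to 11 and K2CO3 in acetone (rt to reflux) changes the mechanism to attack of a phenoxide on an acyl chloride. Only the more acidic, non-chelated 4-OH is deprotonated, and the sequence comes back to the route at 13.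

Step 3 (key step). Under stoichiometric benzyloxide at 65 °C, retro-Michael cleavage, self-condensation of the enone and attack of benzyloxide on the benzylic carbon of the esters may compete with a slow Claisen closure. The fallback sets out from 5 and 6 and runs the two bond formations as separate operations. K2CO3 (0.2 equiv) in THF at rt should give the Michael adduct 7, which is now isolated. NaH (1.1 equiv) with catalytic PhCH2OH in THF at reflux then closes the ring to enolate 8, and acidification with 1 M HCl comes back to the route at 9. This detour makes no compound outside the list (F0).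

Further compounds
F1 | step 4 | benzyl (1S*,6R*)-3-bromo-2-hydroxy-4-oxo-6-propylcyclohex-2-ene-1-carboxylate (racemic) | CCC[C@@H]1CC(=O)C(Br)=C(O)[C@H]1C(=O)OCc1ccccc1
F2 | step 5 | 2,4-dimethoxy-6-propylbenzoyl chloride | CCCc1cc(OC)cc(OC)c1C(Cl)=O
F0 | step 3 | none | none
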